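**Plan**

- Retrosynthesis: the two O–Si bonds are cut first. Next is the C1–C2 bond of the lactam, which opens the six-membered ring to a vinyl isocyanate on C4 and an exocyclic C1=CH2 enol ether on an intact dioxolane. Then N3–C4 is cut (Curtius, from C4–CO2H, from C4–OTf), C1=CH2 goes back to a lactone C=O, the two ketal C5–O bonds go back to (S)-lactic acid plus a symmetrical 1,2-diketone, and the two CH2–CO bonds go back to two equivalents of one benzyl Grignard reagent and an oxalic bis-Weinreb amide.
- Forward: diketone, then dioxolanone (the dioxolane ring arises first), Z-enol triflate, methylidene-dioxolane, acid, acyl azide, isocyanate, radical closure of the lactam ring (which completes the 6,8-dioxa-3-azabicyclo[3.2.1]octane), desilylation.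
- Enabling feature: C1 is a tertiary carbon of the dioxolane ring bonded to ring oxygen O8, so it can become a nucleophilic α-oxy radical (H atom to C1=CH2). C2 is an acyl carbon on N3, so it can be offered as an isocyanate on the arm at C5. Both are acceptor-type carbons (ketone-level C1, acyl C2) and are joined by a radical. The arm bridges one face of the dioxolane, which fixes C1.
- Stereochemistry: C7 comes from (S)-lactic acid. C5 is set by equilibrating ketalisation (benzyl cis to the C7 methyl, epimers separable). C1 follows from the bridging constraint. The Z-enamide comes from a Z-enolate and is carried through triflate, acid, azide and isocyanate with retention.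

Key step: step 10

Remark on the chemistry: locants C1, C2, N3, C4, C5, O6, C7, O8 are those of 6,8-dioxa-3-azabicyclo[3.2.1]octan-2-one (C1 = methyl-bearing bridgehead, C5 = ketal carbon, C7 = CH(CH3)). TIPS = triisopropylsilyl. Compounds 1, 5 and 8 are assumed to be bought. The exocyclic enol ether in 12–15 is acid-labile, so these compounds are handled on base-washed glass and Et3N-deactivated silica.

**Step 1**
Reactants: 1 4-hydroxybenzaldehyde
Product: 2 4-(triisopropylsilyloxy)benzaldehyde
Conditions: TIPSCl, imidazole, DMF, rt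
Reagents that add atoms: triisopropylsilyl chloride, CC(C)[Si](Cl)(C(C)C)C(C)C
Why: Imidazole-promoted silyl ether formation on the phenol; the aryl TIPS ether should survive the Grignard, base, titanium, palladium and radical steps and leave with fluoride at the end.

**Step 2**
Reactants: 2 4-(triisopropylsilyloxy)benzaldehyde
Product: 3 [4-(triisopropylsilyloxy)phenyl]methanol
Conditions: NaBH4, MeOH, 0 °C
Reagents that add atoms: none
Why: Borohydride reduction of the aldehyde to the benzylic alcohol.

**Step 3**
Reactants: 3 [4-(triisopropylsilyloxy)phenyl]methanol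
Product: 4 4-(triisopropylsilyloxy)benzyl chloride
Conditions: SOCl2, pyridine, CH2Cl2, 0 °C to rt
Reagents that add atoms: thionyl chloride, O=S(Cl)Cl
Why: Chlorodehydroxylation through the chlorosulfite, the usual route to 4-alkoxybenzyl chlorides; pyridine takes up HCl so the silyl ether is spared.

**Step 4**
Reactants: 4 4-(triisopropylsilyloxy)benzyl chloride (first of two equivalents); 5 N,N'-dimethoxy-N,N'-dimethyloxamide
Product: 7 1,4-bis[4-(triisopropylsilyloxy)phenyl]butane-2,3-dione, via benzylic Grignard reagent 6 (not isolated)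
Conditions: 4 (2.3 equiv in all), Mg turnings (3 equiv), THF, 0 °C, slow addition; then 5 (1.0 equiv), −78 °C to rt; aq NH4Cl
Reagents that add atoms: [4-(triisopropylsilyloxy)benzyl]magnesium chloride (the second equivalent of Grignard reagent 6, made in the same flask from the second equivalent of 4), Cl[Mg]Cc1ccc(O[Si](C(C)C)(C(C)C)C(C)C)cc1
Why: Grignard formation followed by twofold acyl substitution on the bis-Weinreb amide of oxalic acid, one molecule of 6 adding to each amide carbonyl, so that each benzyl group of the symmetrical diketone comes from one molecule of 4; the chelated tetrahedral intermediates should hold until the quench, so the 1,2-diketone and not a carbinol is expected.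

**Step 5**
Reactants: 7 1,4-bis[4-(triisopropylsilyloxy)phenyl]butane-2,3-dione; 8 (S)-lactic acid
Product: 9 (2R,5S)-5-methyl-2-{[4-(triisopropylsilyloxy)phenyl]acetyl}-2-[4-(triisopropylsilyloxy)benzyl]-1,3-dioxolan-4-one
Conditions: p-TsOH·H2O (cat.), cyclohexane, reflux, Dean–Stark trap; C2 epimers separated on silica, minor epimer returned to the same conditions
Reagents that add atoms: none
Why: Acid-catalysed dehydrative ketalisation of one carbonyl of the symmetrical diketone with the α-hydroxy acid (1,3-dioxolan-4-one formation); C5 is taken unchanged from (S)-lactic acid, and C2 is set under equilibration, where the sp3 benzyl group is expected to prefer the site cis to the C5 methyl while the planar acyl group tolerates the trans site.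

**Step 6**
Reactants: 9 the dioxolanone ketone
Product: 11 (Z)-1-[(2R,5S)-5-methyl-4-oxo-2-[4-(triisopropylsilyloxy)benzyl]-1,3-dioxolan-2-yl]-2-[4-(triisopropylsilyloxy)phenyl]ethenyl trifluoromethanesulfonate, via potassium Z-enolate 10 (not isolated)
Conditions: KN(SiMe3)2 (1.05 equiv), THF, −78 °C; then PhNTf2, −78 to −20 °C
Reagents that add atoms: N-phenylbis(trifluoromethanesulfonimide), O=S(=O)(N(c1ccccc1)S(=O)(=O)C(F)(F)F)C(F)(F)F
Why: Kinetic enolisation of the benzyl ketone (much more acidic than the lactone C5–H) and O-triflation; the Z-enolate, with the aryl group cis to oxygen and away from the quaternary ketal carbon (allylic strain), fixes the alkene geometry of the target.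

**Step 7**
Reactants: 11 the Z-enol triflate
Product: 12 (Z)-1-[(2R,5S)-5-methyl-4-methylidene-2-[4-(triisopropylsilyloxy)benzyl]-1,3-dioxolan-2-yl]-2-[4-(triisopropylsilyloxy)phenyl]ethenyl trifluoromethanesulfonate
Conditions: Cp2TiMe2 (2.5 equiv), toluene, 65 °C, dark; Et3N-deactivated silica
Reagents that add atoms: dimethyltitanocene (Cp2TiMe2), C[Ti+2]C.c1cc[cH-]c1.c1cc[cH-]c1
Why: Petasis methylenation of the lactone carbonyl by the titanium methylidene, a standard conversion of 1,3-dioxolan-4-ones into 4-methylidene-1,3-dioxolanes; vinyl triflate and silyl ethers should be inert and no stereocentre is touched.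

**Step 8**
Reactants: 12 the methylidene-dioxolane enol triflate
Product: 13 (Z)-2-[(2R,5S)-5-methyl-4-methylidene-2-[4-(triisopropylsilyloxy)benzyl]-1,3-dioxolan-2-yl]-3-[4-(triisopropylsilyloxy)phenyl]prop-2-enoic acid
Conditions: Pd(OAc)2 (cat.), PPh3 (cat.), CO (1 atm), H2O, Et3N, DMF, 50 °C; work-up at pH 7–8, carried on as the triethylammonium salt
Reagents that add atoms: carbon monoxide, [C-]#[O+]; water, O
Why: Palladium-catalysed hydroxycarbonylation of the enol triflate (oxidative addition to zerovalent palladium, CO insertion, hydrolysis of the acylpalladium) with retention of alkene geometry; the basic medium and work-up keep the acid from protonating the enol ether.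

**Step 9**
Reactants: 13 the acrylic acid (as its triethylammonium salt)
Product: 14 (Z)-2-[(2R,5S)-5-methyl-4-methylidene-2-[4-(triisopropylsilyloxy)benzyl]-1,3-dioxolan-2-yl]-3-[4-(triisopropylsilyloxy)phenyl]prop-2-enoyl azide
Conditions: DPPA, Et3N, toluene, 0 °C to rt; cold aq NaHCO3 wash; dried toluene solution used directly
Reagents that add atoms: diphenylphosphoryl azide, [N-]=[N+]=NP(=O)(Oc1ccccc1)Oc1ccccc1
Why: Acyl azide formation from the carboxylate through the mixed acyl phosphate, run below the temperature at which the azide rearranges.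

**Step 10**
Reactants: 14 the acyl azide
Product: 16 (1R,5R,7S,Z)-1,7-dimethyl-5-[4-(triisopropylsilyloxy)benzyl]-4-[4-(triisopropylsilyloxy)benzylidene]-6,8-dioxa-3-azabicyclo[3.2.1]octan-2-one, via vinyl isocyanate 15 (not isolated)
Conditions: toluene, 80 °C, 1 h; then THF (0.01 M), Fe(acac)3 (0.5 equiv), PhSiH2(Oi-Pr) (2 equiv), 0 °C to rt, Ar; aq NaHCO3
Reagents that add atoms: none
Why: Proposed new method: heating rearranges acyl azide 14 (Curtius, retention of the Z alkene) to isocyanate 15; the iron hydride generated from Fe(acac)3 and the silane then transfers a hydrogen atom to the terminal carbon of the C1=CH2 enol ether, which creates the C1 methyl group and a nucleophilic tertiary α-alkoxy radical at C1 that adds to the electrophilic carbon of the N=C=O group, and the resulting amidyl radical, delocalised over N3–C4=CH–Ar, is reduced by divalent iron to the amidate and released as the N–H lactam after silyl transfer and work-up. The closest known reaction types are hydrogen-atom-transfer radical cyclisations of alkenes onto C=O, C=N and nitrile acceptors and tin-hydride ring closures of alkyl radicals onto isocyanate carbon; their union with an enol ether donor and a vinyl isocyanate acceptor has not been shown. The ring closed is the six-membered 1,4-oxazin-3-one (C1–C2–N3–C4–C5–O8), by a six-membered closure at the central cumulene carbon (exo to C=O, endo to N=C), which at once completes the 6,8-dioxa-3-azabicyclo[3.2.1]octane. The new stereocentre C1 is controlled by C5: the arm can reach the planar radical only from the dioxolane face it occupies, so C2 is bonded cis to C4 and the new methyl is left on the opposite face, cis to the C7 methyl and the benzyl group. The step needs hydrogen-atom transfer to the 1,1-disubstituted enol ether in preference to the hindered styrenyl alkene, ring closure in preference to reduction or C5–O8 β-scission of the radical, and survival of the isocyanate, which the electron-rich unhindered enol ether, the polarity match, high dilution at 0 °C and an alcohol-free medium should secure; the enamide is expected to settle as the Z isomer, in which the aryl group avoids the quaternary C5.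

**Step 11**
Reactants: 16 the bis-silyl bicyclic lactam
Product: 17 Leptochartamide B
Conditions: Bu4NF (TBAF, 2.4 equiv), AcOH (2.4 equiv), THF, 0 °C
Reagents that add atoms: none
Why: Fluoride-mediated cleavage of the two aryl silyl ethers, buffered with acetic acid so that the phenols, the enamide and the bicyclic ketal do not meet strong base.

**Compound list**

1 | 4-hydroxybenzaldehyde | O=Cc1ccc(O)cc1 | starting material
2 | 4-(triisopropylsilyloxy)benzaldehyde | O=Cc1ccc(O[Si](C(C)C)(C(C)C)C(C)C)cc1 | intermediate
3 | [4-(triisopropylsilyloxy)phenyl]methanol | OCc1ccc(O[Si](C(C)C)(C(C)C)C(C)C)cc1 | intermediate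
4 | 4-(triisopropylsilyloxy)benzyl chloride | ClCc1ccc(O[Si](C(C)C)(C(C)C)C(C)C)cc1 | intermediate
5 | N,N'-dimethoxy-N,N'-dimethyloxamide | CON(C)C(=O)C(=O)N(C)OC | starting material
6 | [4-(triisopropylsilyloxy)benzyl]magnesium chloride | Cl[Mg]Cc1ccc(O[Si](C(C)C)(C(C)C)C(C)C)cc1 | intermediate (not isolated)
7 | 1,4-bis[4-(triisopropylsilyloxy)phenyl]butane-2,3-dione | O=C(Cc1ccc(O[Si](C(C)C)(C(C)C)C(C)C)cc1)C(=O)Cc1ccc(O[Si](C(C)C)(C(C)C)C(C)C)cc1 | intermediate
8 | (S)-lactic acid | C[C@H](O)C(=O)O | starting material
9 | (2R,5S)-5-methyl-2-{[4-(triisopropylsilyloxy)phenyl]acetyl}-2-[4-(triisopropylsilyloxy)benzyl]-1,3-dioxolan-4-one (benzyl cis to the C5 methyl) | C[C@@H]1O[C@](C(=O)Cc2ccc(O[Si](C(C)C)(C(C)C)C(C)C)cc2)(Cc2ccc(O[Si](C(C)C)(C(C)C)C(C)C)cc2)OC1=O | intermediate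
10 | potassium Z-enolate of 9 | C[C@@H]1O[C@](/C([O-])=C/c2ccc(O[Si](C(C)C)(C(C)C)C(C)C)cc2)(Cc2ccc(O[Si](C(C)C)(C(C)C)C(C)C)cc2)OC1=O.[K+] | intermediate (not isolated)
11 | (Z)-1-[(2R,5S)-5-methyl-4-oxo-2-[4-(triisopropylsilyloxy)benzyl]-1,3-dioxolan-2-yl]-2-[4-(triisopropylsilyloxy)phenyl]ethenyl trifluoromethanesulfonate | C[C@@H]1O[C@](/C(OS(=O)(=O)C(F)(F)F)=C/c2ccc(O[Si](C(C)C)(C(C)C)C(C)C)cc2)(Cc2ccc(O[Si](C(C)C)(C(C)C)C(C)C)cc2)OC1=O | intermediate
12 | (Z)-1-[(2R,5S)-5-methyl-4-methylidene-2-[4-(triisopropylsilyloxy)benzyl]-1,3-dioxolan-2-yl]-2-[4-(triisopropylsilyloxy)phenyl]ethenyl trifluoromethanesulfonate | C[C@@H]1O[C@](/C(OS(=O)(=O)C(F)(F)F)=C/c2ccc(O[Si](C(C)C)(C(C)C)C(C)C)cc2)(Cc2ccc(O[Si](C(C)C)(C(C)C)C(C)C)cc2)OC1=C | intermediate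
13 | (Z)-2-[(2R,5S)-5-methyl-4-methylidene-2-[4-(triisopropylsilyloxy)benzyl]-1,3-dioxolan-2-yl]-3-[4-(triisopropylsilyloxy)phenyl]prop-2-enoic acid | C[C@@H]1O[C@](/C(C(=O)O)=C/c2ccc(O[Si](C(C)C)(C(C)C)C(C)C)cc2)(Cc2ccc(O[Si](C(C)C)(C(C)C)C(C)C)cc2)OC1=C | intermediate
14 | (Z)-2-[(2R,5S)-5-methyl-4-methylidene-2-[4-(triisopropylsilyloxy)benzyl]-1,3-dioxolan-2-yl]-3-[4-(triisopropylsilyloxy)phenyl]prop-2-enoyl azide | C[C@@H]1O[C@](/C(C(=O)N=[N+]=[N-])=C/c2ccc(O[Si](C(C)C)(C(C)C)C(C)C)cc2)(Cc2ccc(O[Si](C(C)C)(C(C)C)C(C)C)cc2)OC1=C | intermediate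
15 | (2R,5S)-2-[(Z)-1-isocyanato-2-[4-(triisopropylsilyloxy)phenyl]ethenyl]-5-methyl-4-methylidene-2-[4-(triisopropylsilyloxy)benzyl]-1,3-dioxolane | C[C@@H]1O[C@](/C(N=C=O)=C/c2ccc(O[Si](C(C)C)(C(C)C)C(C)C)cc2)(Cc2ccc(O[Si](C(C)C)(C(C)C)C(C)C)cc2)OC1=C | intermediate (not isolated)
16 | (1R,5R,7S,Z)-1,7-dimethyl-5-[4-(triisopropylsilyloxy)benzyl]-4-[4-(triisopropylsilyloxy)benzylidene]-6,8-dioxa-3-azabicyclo[3.2.1]octan-2-one | C[C@@H]1O[C@]2(Cc3ccc(O[Si](C(C)C)(C(C)C)C(C)C)cc3)O[C@@]1(C)C(=O)N/C2=C\c1ccc(O[Si](C(C)C)(C(C)C)C(C)C)cc1 | intermediate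
17 | Leptochartamide B, (1R,5R,7S,Z)-5-(4-hydroxybenzyl)-4-(4-hydroxybenzylidene)-1,7-dimethyl-6,8-dioxa-3-azabicyclo[3.2.1]octan-2-one | C[C@@H]1O[C@]2(Cc3ccc(O)cc3)O[C@@]1(C)C(=O)N/C2=C\c1ccc(O)cc1 | target

**Step count**

Total: 11 steps. Longest linear sequence: 11 steps (1 to 17); compounds 5 and 8 enter as bought materials.

**Steps most likely to fail**

1. Step 10 (Proposed new method). What may go wrong:
   - The isocyanate may be lost to the hydride and Lewis-acid medium (hydrosilylation, oligomerisation, carbamoylation of the acetylacetonate ligand).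
   - The tertiary radical may be reduced before it closes.
   - Hydrogen-atom transfer may go to the styrenyl alkene.
   - The α-oxy radical may fragment by β-scission of the C5–O8 bond.

   The fallback uses known chemistry only and sets out from compound 12. Benzeneselenol adds without catalyst across the enol ether in the Markovnikov sense to give the selenoketal triflate F1 (both C4 epimers, which is of no consequence). Hydroxycarbonylation as in step 8 gives the selenoketal acid F2, in which no enol ether is left to meet the acid. DPPA and Et3N give the selenoketal acyl azide F3, and heating in toluene gives the selenoketal isocyanate F4 (not isolated). Slow addition of Bu3SnH with Et3B and air in toluene at 0 °C then abstracts the phenylselanyl group. The same C1 radical forms in an inert hydrocarbon and closes onto the isocyanate carbon, the known tin-hydride radical ring closure onto isocyanates. The fallback comes back to the route at compound 16.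

2. Step 5. What may go wrong: weak facial discrimination at the ketal carbon during equilibration, and acid-promoted self-condensation of the enolised diketone.

   The fallback sets out from compound 7. (S)-But-3-yn-2-ol adds to one carbonyl as the hemiketal, whose oxygen closes 5-exo onto the silver-activated alkyne (AgOAc, DBU, MeCN, rt). This is the cycloisomerisation known for propargylic alcohols with CO2 and with activated ketones. It gives the methylidene-dioxolane ketone F5 directly, under kinetic control and without a lactone or a titanium step, and the C2 epimers are separated at this stage. KN(SiMe3)2 then gives the potassium enolate F6 (not isolated), and PhNTf2 returns the sequence to the route at compound 12.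

3. Step 8. What may go wrong: protonation of the exocyclic enol ether by the newly formed carboxylic acid (intramolecular addition or hydrolysis) during carbonylation and work-up.

   The fallback sets out from compound 12. Palladium-catalysed carbonylation in the presence of N-hydroxysuccinimide (Pd(OAc)2, Xantphos, CO, Et3N, DMSO, 60 °C) gives the N-succinimidyl ester F7, so no free acid is formed. NaN3 in aqueous acetone at 0 °C displaces N-hydroxysuccinimide, and the fallback comes back to the route at compound 14.

**Further compounds**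

F1 | step 10 | (Z)-1-[(2R,5S)-4,5-dimethyl-4-(phenylselanyl)-2-[4-(triisopropylsilyloxy)benzyl]-1,3-dioxolan-2-yl]-2-[4-(triisopropylsilyloxy)phenyl]ethenyl trifluoromethanesulfonate (C4 epimers) | C[C@@H]1O[C@](/C(OS(=O)(=O)C(F)(F)F)=C/c2ccc(O[Si](C(C)C)(C(C)C)C(C)C)cc2)(Cc2ccc(O[Si](C(C)C)(C(C)C)C(C)C)cc2)OC1(C)[Se]c1ccccc1
F2 | step 10 | (Z)-2-[(2R,5S)-4,5-dimethyl-4-(phenylselanyl)-2-[4-(triisopropylsilyloxy)benzyl]-1,3-dioxolan-2-yl]-3-[4-(triisopropylsilyloxy)phenyl]prop-2-enoic acid (C4 epimers) | C[C@@H]1O[C@](/C(C(=O)O)=C/c2ccc(O[Si](C(C)C)(C(C)C)C(C)C)cc2)(Cc2ccc(O[Si](C(C)C)(C(C)C)C(C)C)cc2)OC1(C)[Se]c1ccccc1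
F3 | step 10 | (Z)-2-[(2R,5S)-4,5-dimethyl-4-(phenylselanyl)-2-[4-(triisopropylsilyloxy)benzyl]-1,3-dioxolan-2-yl]-3-[4-(triisopropylsilyloxy)phenyl]prop-2-enoyl azide (C4 epimers) | C[C@@H]1O[C@](/C(C(=O)N=[N+]=[N-])=C/c2ccc(O[Si](C(C)C)(C(C)C)C(C)C)cc2)(Cc2ccc(O[Si](C(C)C)(C(C)C)C(C)C)cc2)OC1(C)[Se]c1ccccc1
F4 | step 10 | (2R,5S)-2-[(Z)-1-isocyanato-2-[4-(triisopropylsilyloxy)phenyl]ethenyl]-4,5-dimethyl-4-(phenylselanyl)-2-[4-(triisopropylsilyloxy)benzyl]-1,3-dioxolane (C4 epimers) | C[C@@H]1O[C@](/C(N=C=O)=C/c2ccc(O[Si](C(C)C)(C(C)C)C(C)C)cc2)(Cc2ccc(O[Si](C(C)C)(C(C)C)C(C)C)cc2)OC1(C)[Se]c1ccccc1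
F5 | step 5 | 1-[(2R,5S)-5-methyl-4-methylidene-2-[4-(triisopropylsilyloxy)benzyl]-1,3-dioxolan-2-yl]-2-[4-(triisopropylsilyloxy)phenyl]ethan-1-one | C[C@@H]1O[C@](C(=O)Cc2ccc(O[Si](C(C)C)(C(C)C)C(C)C)cc2)(Cc2ccc(O[Si](C(C)C)(C(C)C)C(C)C)cc2)OC1=C
F6 | step 5 | potassium Z-enolate of F5 | C[C@@H]1O[C@](/C([O-])=C/c2ccc(O[Si](C(C)C)(C(C)C)C(C)C)cc2)(Cc2ccc(O[Si](C(C)C)(C(C)C)C(C)C)cc2)OC1=C.[K+]
F7 | step 8 | N-succinimidyl (Z)-2-[(2R,5S)-5-methyl-4-methylidene-2-[4-(triisopropylsilyloxy)benzyl]-1,3-dioxolan-2-yl]-3-[4-(triisopropylsilyloxy)phenyl]prop-2-enoate | C[C@@H]1O[C@](/C(C(=O)ON2C(=O)CCC2=O)=C/c2ccc(O[Si](C(C)C)(C(C)C)C(C)C)cc2)(Cc2ccc(O[Si](C(C)C)(C(C)C)C(C)C)cc2)OC1=C
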